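**Plan**

1. Locants (germacrane numbering, kept for every intermediate): C1 ketone, C4–C5 epoxide, C6 lactone O–CH, C7=C11 butenolide alkene, C8 methacrylate carbon, C10 acetoxy carbon, C12 lactone carbonyl, C13 acetoxymethyl; ring A = C1–C6, ring B = C1, C6–C10.
2. Retrosynthesis: cut the C8 ester, open the C4–C5 epoxide to a cis-4,5-diol (inversion at C5) and open the lactone C6–O bond (C6 ketone plus C12 methyl ester). Because the C1 ketone and the C6 carbinol are 1,6-related across the ten-membered ring, the two carbonyl carbons are then joined as the tetrasubstituted ring-fusion alkene C1=C6 of a bicyclo[4.4.0]dec-1(6)-ene.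
3. The octalin is cut at C10–CH3, at C6–C7 and C11–C12 (alkyne carbopalladation–carbonylation) and at C1–C10 (aldol), giving a ring A ketone from 3-methylcyclohex-2-en-1-one and a C8–C13 alkynal from a propargyl silyl ether.
4. Forward: ring A first, the chain joined at C1–C10, ring B closed by palladium through C6–C7, methyl added at C10, ozonolysis merging rings A and B into the ten-membered ring, then butenolide, epoxide and the two late esters.
5. Stereochemistry: C4/C5 from a CBS reduction relayed by anti-dihydroxylation; C8 from an asymmetric allylboration; C10 from addition anti to the axial C8 silyloxy group on ring B; C7=C11 geometry from syn-carbopalladation; C6 from chelation-controlled reduction; C5 inverted in the epoxide closure.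

Key step: step 14

Remark: CIP labels are given with the target locants; the C5 label changes with its neighbours (R beside a C6 carbonyl or enol triflate, S beside the C1=C6 alkene or the lactone carbinol) without any change at the centre until step 19. TBS = tert-butyldimethylsilyl, TBDPS = tert-butyldiphenylsilyl.

**Route**

Step 1
Reactants: 1 3-methylcyclohex-2-en-1-one
Product: 2 (R)-3-methylcyclohex-2-en-1-ol
Conditions: (S)-2-methyl-CBS-oxazaborolidine (10 mol %), BH3·SMe2, THF, −20 °C; MeOH
Reagents that add atoms: none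
Why: CBS reduction, in which the oxazaborolidine–borane complex delivers hydride to one carbonyl face with the alkene flank acting as the large group, should give the (R)-carbinol that later steers the diol face.

Step 2
Reactants: 2 (R)-3-methylcyclohex-2-en-1-ol
Product: 3 (1R,2S,3R)-3-methylcyclohexane-1,2,3-triol
Conditions: OsO4 (2 mol %), N-methylmorpholine N-oxide, acetone/H2O, 0 °C to rt
Reagents that add atoms: osmium tetroxide (O=[Os](=O)(=O)=O, catalytic oxygen carrier), N-methylmorpholine N-oxide (C[N+]1([O-])CCOCC1), water (O)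
Why: Upjohn dihydroxylation of a cyclic allylic alcohol takes place anti to the hydroxyl, so the C6 carbinol should relay its configuration to C4 and C5 as a cis-diol on the opposite face.

Step 3
Reactants: 3 (1R,2S,3R)-3-methylcyclohexane-1,2,3-triol
Product: 4 (3aS,4R,7aR)-2,2,7a-trimethylhexahydro-1,3-benzodioxol-4-ol
Conditions: 2,2-dimethoxypropane, PPTS (cat.), CH2Cl2, rt
Reagents that add atoms: 2,2-dimethoxypropane (COC(C)(C)OC)
Why: Acid-catalysed transketalisation closes the dioxolane only across the cis C4/C5 hydroxyls, a trans-fused acetonide on the C5/C6 diol being strained, so the C6 hydroxyl stays free.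

Step 4
Reactants: 4 (3aS,4R,7aR)-2,2,7a-trimethylhexahydro-1,3-benzodioxol-4-ol
Product: 5 (3aR,7aR)-2,2,7a-trimethyltetrahydro-1,3-benzodioxol-4(3aH)-one (ring A ketone: C6 carbonyl, C4/C5 cis-acetonide)
Conditions: Dess–Martin periodinane, pyridine, CH2Cl2, 0 °C to rt
Reagents that add atoms: none
Why: Dess–Martin oxidation of the remaining secondary alcohol is mild and buffered, so the α-alkoxy centre C5 should not epimerise, and it erases the C6 carbinol centre once it has done its relay work.

Step 5
Reactants: 6 tert-butyldimethyl(prop-2-yn-1-yloxy)silane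
Product: 7 4-[(tert-butyldimethylsilyl)oxy]but-2-ynal
Conditions: n-BuLi, THF, −78 °C; DMF, −78 to 0 °C; inverse quench into aq. KH2PO4
Reagents that add atoms: N,N-dimethylformamide (CN(C)C=O)
Why: Formylation of a lithium acetylide with DMF followed by a buffered inverse quench is the standard route to ynals.

Step 6
Reactants: 7 4-[(tert-butyldimethylsilyl)oxy]but-2-ynal
Product: 8 (4S)-7-[(tert-butyldimethylsilyl)oxy]hept-1-en-5-yn-4-ol
Conditions: B-allyldiisopinocampheylborane of the (+)-α-pinene series (salt-free), Et2O, −78 °C; then NaOH, H2O2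
Reagents that add atoms: B-allyldiisopinocampheylborane (C=CCB([C@@H]1C[C@@H]2C[C@H]([C@H]1C)C2(C)C)[C@@H]1C[C@@H]2C[C@H]([C@H]1C)C2(C)C)
Why: Brown allylation through a closed chair transition state delivers allyl to the Si face of the aldehyde, which for an alkynyl aldehyde should give the (S)-carbinol that becomes C8.

Step 7
Reactants: 8 (4S)-7-[(tert-butyldimethylsilyl)oxy]hept-1-en-5-yn-4-ol
Product: 9 (4S)-7-[(tert-butyldimethylsilyl)oxy]-4-[(tert-butyldiphenylsilyl)oxy]hept-1-en-5-yne
Conditions: TBDPSCl, imidazole, DMF, rt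
Reagents that add atoms: tert-butyl(chloro)diphenylsilane (CC(C)(C)[Si](Cl)(c1ccccc1)c1ccccc1)
Why: Standard silylation of a secondary propargylic alcohol; the bulky, acid-stable TBDPS group is chosen to outlast the later acetonide/TBS hydrolysis and to shield one face of ring B.

Step 8
Reactants: 9 (4S)-7-[(tert-butyldimethylsilyl)oxy]-4-[(tert-butyldiphenylsilyl)oxy]hept-1-en-5-yne
Product: 11 (3S)-6-[(tert-butyldimethylsilyl)oxy]-3-[(tert-butyldiphenylsilyl)oxy]hex-4-ynal, via vicinal diol 10 (not isolated)
Conditions: OsO4 (2 mol %), NaIO4, 2,6-lutidine, dioxane/H2O, rt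
Reagents that add atoms: osmium tetroxide (O=[Os](=O)(=O)=O, catalytic oxygen carrier), sodium periodate ([Na+].[O-]I(=O)(=O)=O), water (O)
Why: Lemieux–Johnson cleavage: OsO4 dihydroxylates the terminal alkene far faster than the internal alkyne and NaIO4 cleaves the diol to the aldehyde with loss of one carbon.

Step 9
Reactants: 5 (3aR,7aR)-2,2,7a-trimethyltetrahydro-1,3-benzodioxol-4(3aH)-one; 11 (3S)-6-[(tert-butyldimethylsilyl)oxy]-3-[(tert-butyldiphenylsilyl)oxy]hex-4-ynal
Product: 12 aldol adduct, ketone 5 carrying at C1 the 1-hydroxy-(3S)-3-(TBDPS-oxy)-6-(TBS-oxy)hex-4-yn-1-yl chain (C10–C13; mixture of epimers at C1 and C10)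
Conditions: LDA, THF, −78 °C; then 11, −78 °C; aq. NH4Cl
Reagents that add atoms: none
Why: Kinetic deprotonation occurs at the unhindered C1 methylene and not at the alkoxy-bearing C5 methine, and the lithium enolate adds to the aldehyde in a directed aldol reaction whose two new centres are both erased in steps 10 and 11.

Step 10
Reactants: 12 aldol adduct
Product: 13 1,3-diketone (C6 and C10 carbonyls; (4R,5R,8S); enolised)
Conditions: Dess–Martin periodinane, pyridine, CH2Cl2, rt
Reagents that add atoms: none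
Why: Dess–Martin oxidation of a β-hydroxy ketone to the 1,3-diketone is standard and tolerates the acetonide, the alkyne and both silyl ethers.

Step 11
Reactants: 13 1,3-diketone
Product: 14 ring A enol triflate (C1=C6, OTf on C6, C10 ketone cis to it; (4R,5R,8S))
Conditions: Tf2O, iPr2NEt, CH2Cl2, −78 °C
Reagents that add atoms: trifluoromethanesulfonic anhydride (O=S(=O)(OS(=O)(=O)C(F)(F)F)C(F)(F)F)
Why: 2-Acylcyclohexanones are enolised into the ring (C1=C6 enol hydrogen-bonded to the exocyclic carbonyl), and O-sulfonylation of that enol gives the ring enol triflate, as known for 2-acetylcyclohexanone.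

Step 12
Reactants: 14 ring A enol triflate
Product: 15 bicyclo[4.4.0]dec-1(6)-ene dienone ester (C10 ketone; exocyclic C7=C11 with CO2Me cis to C6 and CH2OTBS cis to C8; (4R,5S,8S))
Conditions: PdCl2(PPh3)2 (5 mol %), CO (1 atm), MeOH (10 equiv), Et3N, DMF, 60 °C
Reagents that add atoms: carbon monoxide ([C-]#[O+]), methanol (CO)
Why: Oxidative addition of zerovalent palladium into C6–OTf, 6-exo-dig syn-carbopalladation of the tethered alkyne (closing ring B through C6–C7), CO insertion at C11 and methanolysis form a cyclic carbopalladation–carbonylative esterification cascade known for alkenyl halides and triflates bearing an alkyne, and the syn addition places the ester cis to C6; C13 carries a silyl ether because an acetate there could leave by β-elimination from the C11–Pd intermediate.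

Step 13
Reactants: 15 bicyclic dienone ester
Product: 17 octalin acetate ((4R,5S,8S,10R); C10 methyl and acetoxy; dienoate as in 15), via tertiary C10 alkoxide 16 (not isolated)
Conditions: MeLi, CeCl3, THF, −78 °C; then Ac2O, DMAP (cat.), −78 to 0 °C
Reagents that add atoms: methyllithium ([Li]C), acetic anhydride (CC(=O)OC(C)=O)
Why: The weakly basic organocerium reagent adds 1,2 to the enolisable C10 ketone and spares the hindered ester, approaching anti to the C8 silyloxy group that allylic 1,3-strain with the C11 CH2OTBS arm holds pseudo-axial, so the new oxygen is cis to the C8 oxygen (10R), and the alkoxide is acetylated in the same flask.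

Step 14
Reactants: 17 octalin acetate
Product: 19 cyclodecane-1,6-dione ((4R,5R,8S,10R); C6 ketone conjugated to C7=C11), via secondary ozonide 18 (not isolated)
Conditions: O3, CH2Cl2, −78 °C, Sudan Red 7B as end-point indicator; then PPh3, −78 °C to rt
Reagents that add atoms: ozone ([O-][O+]=O)
Why: Ozone adds as a 1,3-dipole to C1=C6, the primary ozonide splits into a ketone and a carbonyl oxide that stay tethered and recombine to the secondary ozonide 18, and PPh3 removes one oxygen to release the C1 and C6 ketones. The closest known reaction is the ozonolysis of 9,10-octalin to cyclodecane-1,6-dione. No ring is closed by bond formation: cutting the bond shared by rings A and B merges the two six-membered rings into the ten-membered carbocycle, so no mode of closure applies. No stereocentre is created, and C4, C5, C8 and C10, set earlier on the rigid octalin, are carried through unchanged because the work-up is neutral. The step needs site selectivity for C1=C6 over C7=C11, which the substrate secures because C1=C6 bears four carbon substituents whereas C7=C11 is deactivated by the ester on C11, with the indicator dye marking the end-point. Neutral phosphine reduction also avoids transannular aldol reaction of the 1,6-dione and β-elimination of the C4 oxygen from a C5 enolate.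

Step 15
Reactants: 19 cyclodecane-1,6-dione
Product: 21 butenolide acetonide ((4R,5S,6S,8S,10R); 6,12-olide, C1 ketone retained), via C6 hydroxy ester 20 (not isolated)
Conditions: Zn(BH4)2, Et2O, −30 °C; aq. NH4Cl; then PPTS (cat.), CH2Cl2, rt
Reagents that add atoms: none
Why: Zn(BH4)2 reduces the C6 carbonyl, activated by conjugation and by chelation to the C5 acetal oxygen, faster than the hindered C1 ketone and in the 1,2-sense, hydride reaching the chelate from the C5–H side (Cram-chelate, new oxygen anti to the C5 oxygen, 6S), and the alkoxide closes onto the cis ester to the butenolide.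

Step 16
Reactants: 21 butenolide acetonide
Product: 22 triol lactone (free C4, C5 and C13 hydroxyls; (4R,5S,6S,8S,10R))
Conditions: CF3CO2H/H2O/THF (1:1:4), 0 °C to rt
Reagents that add atoms: none
Why: Aqueous acid hydrolyses the acetonide and the primary allylic TBS ether while the secondary TBDPS ether, the tertiary acetate and the butenolide are stable; any transannular C1/C4 hemiketal of 22 is in equilibrium with the open form that reacts later.

Step 17
Reactants: 22 triol lactone
Product: 23 13-O-acetyl diol lactone (free C4 and C5 hydroxyls)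
Conditions: Ac2O (1.1 equiv), pyridine, CH2Cl2, −20 °C
Reagents that add atoms: acetic anhydride (CC(=O)OC(C)=O)
Why: A primary allylic alcohol is acetylated much faster than the hindered secondary C5 and the tertiary C4 hydroxyls, so one equivalent at low temperature should acetylate C13–OH only.

Step 18
Reactants: 23 13-O-acetyl diol lactone
Product: 24 C5 mesylate ((4R,5S,6S,8S,10R); free tertiary C4 hydroxyl)
Conditions: MsCl, pyridine, DMAP (cat.), CH2Cl2, 0 °C
Reagents that add atoms: methanesulfonyl chloride (CS(=O)(=O)Cl)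
Why: Sulfonylation selects the secondary C5 hydroxyl over the tertiary one, and pyridine as the only base is too weak to start vinylogous elimination through C6–H.

Step 19
Reactants: 24 C5 mesylate
Product: 25 8-O-TBDPS epoxy lactone ((4R,5R,6S,8S,10R); trans-4,5-epoxide)
Conditions: Cs2CO3, MeCN, 0 °C to rt
Reagents that add atoms: none
Why: Williamson-type 3-exo-tet closure, in which the C4 alkoxide displaces the C5 mesylate with inversion (5S to 5R), gives the trans-epoxide that a six-membered ring could not hold, and the intramolecular displacement should outrun elimination through the butenolide γ-anion.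

Step 20
Reactants: 25 8-O-TBDPS epoxy lactone
Product: 26 8-hydroxy epoxy lactone (8-O-desmethacryloyl glaucolide A)
Conditions: Bu4NF, AcOH (1:1), THF, 0 °C to rt
Reagents that add atoms: none
Why: Fluoride cleaves the silyl ether, and buffering with acetic acid keeps the medium from opening the epoxide, moving the acetates or deprotonating C6.

Step 21
Reactants: 26 8-hydroxy epoxy lactone
Product: 27 glaucolide A
Conditions: methacrylic anhydride, DMAP, pyridine, CH2Cl2, 0 °C to rt
Reagents that add atoms: methacrylic anhydride (C=C(C)C(=O)OC(=O)C(C)=C)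
Why: DMAP-catalysed acylation of the secondary C8 alcohol under weakly basic conditions installs the methacrylate without disturbing the epoxide, the butenolide or the acetates.

**Compound list**

1 | 3-methylcyclohex-2-en-1-one | CC1=CC(=O)CCC1 | starting material
2 | (R)-3-methylcyclohex-2-en-1-ol | CC1=C[C@H](O)CCC1 | intermediate
3 | (1R,2S,3R)-3-methylcyclohexane-1,2,3-triol | O[C@@H]1CCC[C@@](C)(O)[C@H]1O | intermediate
4 | (3aS,4R,7aR)-2,2,7a-trimethylhexahydro-1,3-benzodioxol-4-ol | O[C@@H]1CCC[C@@]2(C)OC(C)(C)O[C@@H]12 | intermediate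
5 | (3aR,7aR)-2,2,7a-trimethyltetrahydro-1,3-benzodioxol-4(3aH)-one | O=C1CCC[C@@]2(C)OC(C)(C)O[C@@H]12 | intermediate
6 | tert-butyldimethyl(prop-2-yn-1-yloxy)silane | C#CCO[Si](C)(C)C(C)(C)C | starting material
7 | 4-[(tert-butyldimethylsilyl)oxy]but-2-ynal | O=CC#CCO[Si](C)(C)C(C)(C)C | intermediate
8 | (4S)-7-[(tert-butyldimethylsilyl)oxy]hept-1-en-5-yn-4-ol | C=CC[C@H](O)C#CCO[Si](C)(C)C(C)(C)C | intermediate
9 | (4S)-7-[(tert-butyldimethylsilyl)oxy]-4-[(tert-butyldiphenylsilyl)oxy]hept-1-en-5-yne | C=CC[C@H](O[Si](c1ccccc1)(c1ccccc1)C(C)(C)C)C#CCO[Si](C)(C)C(C)(C)C | intermediate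
10 | (4S)-7-[(tert-butyldimethylsilyl)oxy]-4-[(tert-butyldiphenylsilyl)oxy]hept-5-yne-1,2-diol (C2 epimers; not isolated) | OCC(O)C[C@H](O[Si](c1ccccc1)(c1ccccc1)C(C)(C)C)C#CCO[Si](C)(C)C(C)(C)C | intermediate
11 | (3S)-6-[(tert-butyldimethylsilyl)oxy]-3-[(tert-butyldiphenylsilyl)oxy]hex-4-ynal | O=CC[C@H](O[Si](c1ccccc1)(c1ccccc1)C(C)(C)C)C#CCO[Si](C)(C)C(C)(C)C | intermediate
12 | (3aR,7aR)-5-[(3S)-6-(TBS-oxy)-3-(TBDPS-oxy)-1-hydroxyhex-4-yn-1-yl]-2,2,7a-trimethyltetrahydro-1,3-benzodioxol-4(3aH)-one (epimers at C1 and C10) | O=C1C(C(O)C[C@H](O[Si](c3ccccc3)(c3ccccc3)C(C)(C)C)C#CCO[Si](C)(C)C(C)(C)C)CC[C@@]2(C)OC(C)(C)O[C@@H]12 | intermediate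
13 | (3aR,7aR)-5-[(3S)-6-(TBS-oxy)-3-(TBDPS-oxy)hex-4-ynoyl]-2,2,7a-trimethyltetrahydro-1,3-benzodioxol-4(3aH)-one (1,3-diketone) | O=C1C(C(=O)C[C@H](O[Si](c3ccccc3)(c3ccccc3)C(C)(C)C)C#CCO[Si](C)(C)C(C)(C)C)CC[C@@]2(C)OC(C)(C)O[C@@H]12 | intermediate
14 | (3aR,7aR)-5-[(3S)-6-(TBS-oxy)-3-(TBDPS-oxy)hex-4-ynoyl]-2,2,7a-trimethyl-3a,6,7,7a-tetrahydro-1,3-benzodioxol-4-yl trifluoromethanesulfonate | O=C(C[C@H](O[Si](c1ccccc1)(c1ccccc1)C(C)(C)C)C#CCO[Si](C)(C)C(C)(C)C)C1=C(OS(=O)(=O)C(F)(F)F)[C@@H]2OC(C)(C)O[C@]2(C)CC1 | intermediate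
15 | (4R,5S,8S)-bicyclo[4.4.0]dec-1(6)-en-10-one dienoate: C4/C5 cis-acetonide, 8-OTBDPS, C7=C11 with CO2Me cis to C6 and CH2OTBS cis to C8 | C12=C(/C(=C(/CO[Si](C)(C)C(C)(C)C)C(=O)OC)[C@@H](O[Si](c3ccccc3)(c3ccccc3)C(C)(C)C)CC1=O)[C@@H]1OC(C)(C)O[C@]1(C)CC2 | intermediate
16 | (4R,5S,8S,10R)-C10 methyl carbinol of 15, formed as its alkoxide (not isolated) | C12=C(/C(=C(/CO[Si](C)(C)C(C)(C)C)C(=O)OC)[C@@H](O[Si](c3ccccc3)(c3ccccc3)C(C)(C)C)C[C@@]1(C)O)[C@@H]1OC(C)(C)O[C@]1(C)CC2 | intermediate
17 | (4R,5S,8S,10R)-1(6)-octalin dienoate: C4/C5 cis-acetonide, 8-OTBDPS, 10-methyl-10-acetoxy, 13-OTBS, methyl ester cis to C6 | C12=C(/C(=C(/CO[Si](C)(C)C(C)(C)C)C(=O)OC)[C@@H](O[Si](c3ccccc3)(c3ccccc3)C(C)(C)C)C[C@@]1(C)OC(C)=O)[C@@H]1OC(C)(C)O[C@]1(C)CC2 | intermediate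
18 | secondary ozonide (1,2,4-trioxolane across C1 and C6) of 17 (not isolated) | C134OOC(O1)(/C(=C(/CO[Si](C)(C)C(C)(C)C)C(=O)OC)[C@@H](O[Si](c5ccccc5)(c5ccccc5)C(C)(C)C)C[C@@]4(C)OC(C)=O)[C@@H]2OC(C)(C)O[C@]2(C)CC3 | intermediate
19 | (4R,5R,8S,10R)-cyclodecane-1,6-dione alkylidene ester: C4/C5 cis-acetonide, 8-OTBDPS, 10-acetoxy, 13-OTBS | O=C1CC[C@@]2(C)OC(C)(C)O[C@H]2C(=O)/C(=C(/CO[Si](C)(C)C(C)(C)C)C(=O)OC)[C@@H](O[Si](c3ccccc3)(c3ccccc3)C(C)(C)C)C[C@@]1(C)OC(C)=O | intermediate
20 | (4R,5S,6S,8S,10R)-C6 hydroxy methyl ester (not isolated) | O=C1CC[C@@]2(C)OC(C)(C)O[C@H]2[C@@H](O)/C(=C(/CO[Si](C)(C)C(C)(C)C)C(=O)OC)[C@@H](O[Si](c3ccccc3)(c3ccccc3)C(C)(C)C)C[C@@]1(C)OC(C)=O | intermediate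
21 | (4R,5S,6S,8S,10R)-6,12-olide (butenolide) with C4/C5 acetonide, 8-OTBDPS, 13-OTBS, 10-acetoxy, C1 ketone | O=C1CC[C@@]2(C)OC(C)(C)O[C@H]2[C@H]2OC(=O)C(CO[Si](C)(C)C(C)(C)C)=C2[C@@H](O[Si](c3ccccc3)(c3ccccc3)C(C)(C)C)C[C@@]1(C)OC(C)=O | intermediate
22 | (4R,5S,6S,8S,10R)-4,5,13-triol butenolide, 8-OTBDPS | O=C1CC[C@@](C)(O)[C@@H](O)[C@H]2OC(=O)C(CO)=C2[C@@H](O[Si](c3ccccc3)(c3ccccc3)C(C)(C)C)C[C@@]1(C)OC(C)=O | intermediate
23 | (4R,5S,6S,8S,10R)-13-O-acetyl-4,5-diol butenolide, 8-OTBDPS | O=C1CC[C@@](C)(O)[C@@H](O)[C@H]2OC(=O)C(COC(C)=O)=C2[C@@H](O[Si](c3ccccc3)(c3ccccc3)C(C)(C)C)C[C@@]1(C)OC(C)=O | intermediate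
24 | (4R,5S,6S,8S,10R)-5-O-mesyl-13-O-acetyl-4-hydroxy butenolide, 8-OTBDPS | O=C1CC[C@@](C)(O)[C@@H](OS(C)(=O)=O)[C@H]2OC(=O)C(COC(C)=O)=C2[C@@H](O[Si](c3ccccc3)(c3ccccc3)C(C)(C)C)C[C@@]1(C)OC(C)=O | intermediate
25 | (4R,5R,6S,8S,10R)-8-O-TBDPS-8-O-desmethacryloyl glaucolide A | O=C1CC[C@@]2(C)O[C@@H]2[C@H]2OC(=O)C(COC(C)=O)=C2[C@@H](O[Si](c3ccccc3)(c3ccccc3)C(C)(C)C)C[C@@]1(C)OC(C)=O | intermediate
26 | (4R,5R,6S,8S,10R)-8-O-desmethacryloyl glaucolide A (free C8 hydroxyl) | O=C1CC[C@@]2(C)O[C@@H]2[C@H]2OC(=O)C(COC(C)=O)=C2[C@@H](O)C[C@@]1(C)OC(C)=O | intermediate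
27 | glaucolide A, (4R,5R,6S,8S,10R) | C=C(C)C(=O)O[C@H]1C[C@@](C)(OC(C)=O)C(=O)CC[C@@]2(C)O[C@@H]2[C@H]2OC(=O)C(COC(C)=O)=C12 | target

**Totals**

Total step count: 21. Longest linear sequence: 17 steps (steps 1–4 then 9–21 from 3-methylcyclohex-2-en-1-one; the alkynal branch, steps 5–8 then 9–21, is equally long).

**Steps most likely to fail**

Step 12. The alkenylpalladium at C6 may be carbonylated before it has added to the alkyne, giving a premature ester at C6, or the base may induce loss of the C8 silyloxy group. The fallback divides the cascade and sets out from 14. Cyclisation without CO, with borylative capture of the C11–Pd bond (Pd(OAc)2, PPh3, B2pin2, KOAc, toluene), would give the C11 pinacol boronate F1 with the same syn geometry. Oxidative methoxycarbonylation of the C–B bond with retention (Pd(OAc)2, PPh3, p-benzoquinone, CO, MeOH) then comes back to the route at 15.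

Step 15. Hydride may also attack the C1 ketone or add in the conjugate sense, and facial selectivity at C6 may be poor in the flexible ten-membered ring. The fallback sets out from 19 and changes both the order and the directing group. Aqueous CF3CO2H first removes the acetonide and the primary TBS ether to give the keto triol F2, in which the freed C4 hydroxyl can mask the C1 ketone as its transannular hemiketal. Zn(BH4)2 then reduces the α-hydroxy ketone through the zinc alkoxide chelate of the free C5 hydroxyl (anti-selective) to the hydroxy ester F3, which lactonises and comes back to the route at 22.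

Step 19. Deprotonation at C6 (the butenolide γ-position) followed by loss of the mesylate would give a C5=C6 alkylidene butenolide in competition with ring closure. The fallback sets out from diol 23 and avoids both the sulfonate and the base: Mitsunobu cyclodehydration (PPh3, diisopropyl azodicarboxylate, toluene) activates the secondary C5 hydroxyl as its oxyphosphonium ion, and the C4 hydroxyl displaces it with inversion under neutral conditions. This comes back to the route at 25 and makes no new compound (F0).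

**Further compounds**

F1 | step 12 | C11 pinacol boronate of the cyclised dienone (Bpin cis to C6, CH2OTBS cis to C8; (4R,5S,8S)) | C12=C(/C(=C(/CO[Si](C)(C)C(C)(C)C)B3OC(C)(C)C(C)(C)O3)[C@@H](O[Si](c4ccccc4)(c4ccccc4)C(C)(C)C)CC1=O)[C@@H]1OC(C)(C)O[C@]1(C)CC2
F2 | step 15 | (4R,5R,8S,10R)-4,5,13-trihydroxy cyclodecane-1,6-dione methyl ester, 8-OTBDPS | O=C1CC[C@@](C)(O)[C@@H](O)C(=O)/C(=C(/CO)C(=O)OC)[C@@H](O[Si](c3ccccc3)(c3ccccc3)C(C)(C)C)C[C@@]1(C)OC(C)=O
F3 | step 15 | (4R,5S,6S,8S,10R)-4,5,6,13-tetrahydroxy methyl ester, 8-OTBDPS | O=C1CC[C@@](C)(O)[C@@H](O)[C@@H](O)/C(=C(/CO)C(=O)OC)[C@@H](O[Si](c3ccccc3)(c3ccccc3)C(C)(C)C)C[C@@]1(C)OC(C)=O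
F0 | step 19 | none | none
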